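**Plan**

Locants for the bicyclic compounds follow 1-benzoxepine (O1, C2–C5, C5a, C6–C9, C9a).

- Retrosynthesis: the C2–H/CH2Br pair goes back to an exocyclic enol ether and then to a lactone carbonyl at C2. The oxepene is cut at C4–C5 (alkenyl iodide plus primary alkyl iodide), then at the ester O1–C2 bond. Ring A is opened by the polyene disconnection (C5a–C6, C9a–O, C7–Br) to geranyl tert-butyl carbonate.
- Forward: ring A by bromonium cyclisation, acylation of the tertiary C9a–OH with a (Z)-3-iodoacrylic acid, closure of ring B at C4–C5, then conversion of the lactone C=O into CH(CH2Br).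
- Enabling feature: in ring A the C9a oxygen and the C5 methylene on C5a are trans-diequatorial neighbours. The hindered tertiary oxygen can therefore carry C2–C3=C4 as an acyl group, and the tertiary–secondary ether problem becomes a lactone problem solved by one C(sp2)–C(sp3) closure.
- Stereochemistry: C7 from catalyst-controlled bromonium formation; C5a and C9a from anti addition across the E olefin in a chair; ring olefin geometry from the Z iodoacrylate; C2 from hydroboration of the enol ether on the face opposite the axial C9a methyl.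

Key step: step 9

Remark: the enantiomer of the Lewis-base catalyst in step 2 is taken to be the one that gives the 7S bromide.

**Route**

Step 1
Reactants: 1 geraniol
Product: 2 geranyl tert-butyl carbonate
Conditions: n-BuLi, THF, −78 °C; then Boc2O, −78 °C to rt
Reagents that add atoms: di-tert-butyl dicarbonate, CC(C)(C)OC(=O)OC(=O)OC(C)(C)C
Why: O-acylation of the lithium alkoxide with Boc2O should give the allylic carbonate that later serves as the internal oxygen terminator.

Step 2
Reactants: 2 geranyl tert-butyl carbonate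
Product: 3 (4aR,6S,8aS)-6-bromo-5,5,8a-trimethylhexahydro-4H-1,3-benzodioxin-2-one
Conditions: 1,3-dibromo-5,5-dimethylhydantoin (0.55 equiv), chiral BINOL-derived N-triflyl thiophosphoramide (10 mol %), toluene–CH2Cl2, −78 to −40 °C; aq. Na2S2O3
Reagents that add atoms: 1,3-dibromo-5,5-dimethylhydantoin, CC1(C)N(Br)C(=O)N(Br)C1=O
Why: Catalytic enantioselective bromonium-induced polyene cyclisation with carbonate termination: the Lewis-base-bound electrophilic bromine should select one face of the terminal olefin (sets C–Br), the E olefin opens the bromonium at its tertiary carbon through a chair with bromine equatorial, and the Boc carbonyl oxygen traps the tertiary cation anti with loss of isobutene (sets the trans ring-fusion C–H and C–O centres).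

Step 3
Reactants: 3 (4aR,6S,8aS)-6-bromo-5,5,8a-trimethylhexahydro-4H-1,3-benzodioxin-2-one
Product: 4 (1S,2R,4S)-4-bromo-2-(hydroxymethyl)-1,3,3-trimethylcyclohexan-1-ol
Conditions: K2CO3 (cat.), MeOH, rt
Reagents that add atoms: none
Why: Base-catalysed methanolysis of the cyclic carbonate should free the primary and tertiary hydroxyls without touching the hindered equatorial secondary bromide.

Step 4
Reactants: 4 (1S,2R,4S)-4-bromo-2-(hydroxymethyl)-1,3,3-trimethylcyclohexan-1-ol
Product: 5 (1S,2S,4S)-4-bromo-2-(iodomethyl)-1,3,3-trimethylcyclohexan-1-ol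
Conditions: I2, PPh3, imidazole, CH2Cl2, 0 °C to rt
Reagents that add atoms: iodine, II
Why: Appel-type iodination should be selective for the primary alcohol, since the tertiary alcohol cannot be displaced under these conditions.

Step 5
Reactants: 6 ethyl propiolate
Product: 7 ethyl (2Z)-2-(hydroxymethyl)-3-iodoprop-2-enoate
Conditions: MgI2, monomeric CH2O (cracked from paraformaldehyde), CH2Cl2, −78 to 0 °C
Reagents that add atoms: formaldehyde, C=O; magnesium diiodide, [Mg+2].[I-].[I-]
Why: Halo-aldol (β-iodo Morita–Baylis–Hillman-type) reaction: iodide adds to the magnesium-activated ynoate and the iodoallenolate is hydroxymethylated, the kinetic product having iodine cis to the ester (Z).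

Step 6
Reactants: 7 ethyl (2Z)-2-(hydroxymethyl)-3-iodoprop-2-enoate
Product: 8 ethyl (2Z)-2-({[tert-butyl(dimethyl)silyl]oxy}methyl)-3-iodoprop-2-enoate
Conditions: TBSCl, imidazole, CH2Cl2, 0 °C to rt
Reagents that add atoms: tert-butyl(chloro)dimethylsilane, CC(C)(C)[Si](C)(C)Cl
Why: Standard silylation should mask the future C3 hydroxymethyl group so that only one primary alcohol is present at the bromination stage.

Step 7
Reactants: 8 ethyl (2Z)-2-({[tert-butyl(dimethyl)silyl]oxy}methyl)-3-iodoprop-2-enoate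
Product: 9 (2Z)-2-({[tert-butyl(dimethyl)silyl]oxy}methyl)-3-iodoprop-2-enoic acid
Conditions: LiOH, THF–H2O, 0 °C; then 1 M HCl to pH 3 at 0 °C
Reagents that add atoms: lithium hydroxide, [Li+].[OH-]
Why: Mild saponification should cleave the ethyl ester while the primary silyl ether and the Z iodoalkene survive cold hydroxide.

Step 8
Reactants: 5 (1S,2S,4S)-4-bromo-2-(iodomethyl)-1,3,3-trimethylcyclohexan-1-ol; 9 (2Z)-2-({[tert-butyl(dimethyl)silyl]oxy}methyl)-3-iodoprop-2-enoic acid
Product: 11 (1S,2S,4S)-4-bromo-2-(iodomethyl)-1,3,3-trimethylcyclohexyl (2Z)-2-({[tert-butyl(dimethyl)silyl]oxy}methyl)-3-iodoprop-2-enoate, via acid chloride 10 (not isolated)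
Conditions: 9, 1-chloro-N,N,2-trimethylprop-1-en-1-amine, CH2Cl2, 0 °C to rt; separately 5, NaN(SiMe3)2, THF, −78 °C; add the acid chloride solution, −78 to −20 °C
Reagents that add atoms: none
Why: Acylation of the preformed tertiary alkoxide by an acid chloride made under neutral conditions should overcome the hindrance of the tertiary alcohol, the low temperature keeping the alkoxide from displacing the neighbouring iodide and the carbonyl being attacked far faster than the iodoalkene.

Step 9
Reactants: 11 (1S,2S,4S)-4-bromo-2-(iodomethyl)-1,3,3-trimethylcyclohexyl (2Z)-2-({[tert-butyl(dimethyl)silyl]oxy}methyl)-3-iodoprop-2-enoate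
Product: 12 (5aS,7S,9aS)-7-bromo-3-({[tert-butyl(dimethyl)silyl]oxy}methyl)-6,6,9a-trimethyl-5a,6,7,8,9,9a-hexahydro-1-benzoxepin-2(5H)-one
Conditions: NiBr2(dme) (20 mol %), 4,4′-di-tert-butyl-2,2′-bipyridine, manganese powder, NaI, DMA, 25 °C, slow addition of 11 to 0.005 M
Reagents that add atoms: none
Why: Zerovalent nickel should insert into the alkenyl C–I bond of the iodoacrylate, the reduced alkenylnickel then abstracts iodine from the primary C–I bond, and the resulting primary radical is captured at nickel so that reductive elimination from trivalent nickel forges the C4–C5 bond (direct addition of the same radical to the iodoacrylate β-carbon with loss of an iodine atom would give the same product). The closest known reaction type is the nickel-catalysed reductive cross-electrophile coupling of alkenyl halides with alkyl halides, run here intramolecularly at high dilution. Ring B closes in a 7-endo sense with respect to the acrylate, so both olefinic carbons lie in the ring and the cis olefin encoded by the Z iodoacrylate is the only one that can form. No new stereocentre arises; the trans-diequatorial ester oxygen and CH2I arm on adjacent carbons of the chair hold the two reacting carbons within reach. The step needs selectivity for the primary iodide over the secondary bromide, which the much faster halogen abstraction from C–I and the hindered neopentyl-type equatorial C–Br should secure, and it needs cyclisation to outrun oligomerisation, which slow addition secures.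

Step 10
Reactants: 12 (5aS,7S,9aS)-7-bromo-3-({[tert-butyl(dimethyl)silyl]oxy}methyl)-6,6,9a-trimethyl-5a,6,7,8,9,9a-hexahydro-1-benzoxepin-2(5H)-one
Product: 13 tert-butyl{[(5aS,7S,9aS)-7-bromo-6,6,9a-trimethyl-2-methylidene-2,5,5a,6,7,8,9,9a-octahydro-1-benzoxepin-3-yl]methoxy}dimethylsilane
Conditions: Cp2TiMe2, toluene, 70 °C, dark
Reagents that add atoms: dimethyltitanocene, C[Ti+2]C.c1cc[cH-]c1.c1cc[cH-]c1
Why: Petasis methylenation (cycloaddition and cycloreversion of titanocene methylidene with the lactone carbonyl) should turn the acyl helper into the exocyclic enol ether whose CH2 becomes the bromomethyl carbon.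

Step 11
Reactants: 13 tert-butyl{[(5aS,7S,9aS)-7-bromo-6,6,9a-trimethyl-2-methylidene-2,5,5a,6,7,8,9,9a-octahydro-1-benzoxepin-3-yl]methoxy}dimethylsilane
Product: 15 [(2R,5aS,7S,9aS)-7-bromo-3-({[tert-butyl(dimethyl)silyl]oxy}methyl)-6,6,9a-trimethyl-2,5,5a,6,7,8,9,9a-octahydro-1-benzoxepin-2-yl]methanol, via B-alkyl-9-BBN adduct 14 (not isolated)
Conditions: 9-BBN, THF, 0 °C to rt; then aq. NaOH, 30% H2O2, 0 °C
Reagents that add atoms: hydrogen peroxide, OO
Why: Hydroboration–oxidation of the exocyclic enol ether should place boron on the terminal carbon (β to oxygen) in preference to the trisubstituted ring olefin, and deliver hydrogen to C2 from the face opposite the axial C9a methyl, which sets the 2R centre with CH2OH cis to that methyl.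

Step 12
Reactants: 15 [(2R,5aS,7S,9aS)-7-bromo-3-({[tert-butyl(dimethyl)silyl]oxy}methyl)-6,6,9a-trimethyl-2,5,5a,6,7,8,9,9a-octahydro-1-benzoxepin-2-yl]methanol
Product: 16 tert-butyl{[(2R,5aS,7S,9aS)-7-bromo-2-(bromomethyl)-6,6,9a-trimethyl-2,5,5a,6,7,8,9,9a-octahydro-1-benzoxepin-3-yl]methoxy}dimethylsilane
Conditions: CBr4, PPh3, 2,6-lutidine, CH2Cl2, 0 °C
Reagents that add atoms: tetrabromomethane, BrC(Br)(Br)Br
Why: Appel bromination should convert the only free primary alcohol into the bromide without touching C2 or the silyl ether.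

Step 13
Reactants: 16 tert-butyl{[(2R,5aS,7S,9aS)-7-bromo-2-(bromomethyl)-6,6,9a-trimethyl-2,5,5a,6,7,8,9,9a-octahydro-1-benzoxepin-3-yl]methoxy}dimethylsilane
Product: 17 [(2R,5aS,7S,9aS)-7-bromo-2-(bromomethyl)-6,6,9a-trimethyl-2,5,5a,6,7,8,9,9a-octahydro-1-benzoxepin-3-yl]methanol
Conditions: HF·pyridine, THF–pyridine, 0 °C to rt
Reagents that add atoms: none
Why: Acidic fluoride desilylation should free the allylic alcohol without generating an alkoxide that could displace the neighbouring primary bromide.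

**Compound list**

1 | geraniol, (2E)-3,7-dimethylocta-2,6-dien-1-ol | CC(C)=CCC/C(C)=C/CO | starting material
2 | geranyl tert-butyl carbonate | CC(C)=CCC/C(C)=C/COC(=O)OC(C)(C)C | intermediate
3 | (4aR,6S,8aS)-6-bromo-5,5,8a-trimethylhexahydro-4H-1,3-benzodioxin-2-one | CC1(C)[C@@H](Br)CC[C@]2(C)OC(=O)OC[C@@H]12 | intermediate
4 | (1S,2R,4S)-4-bromo-2-(hydroxymethyl)-1,3,3-trimethylcyclohexan-1-ol | CC1(C)[C@@H](Br)CC[C@](C)(O)[C@H]1CO | intermediate
5 | (1S,2S,4S)-4-bromo-2-(iodomethyl)-1,3,3-trimethylcyclohexan-1-ol | CC1(C)[C@@H](Br)CC[C@](C)(O)[C@H]1CI | intermediate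
6 | ethyl propiolate | C#CC(=O)OCC | starting material
7 | ethyl (2Z)-2-(hydroxymethyl)-3-iodoprop-2-enoate | OC/C(C(=O)OCC)=C/I | intermediate
8 | ethyl (2Z)-2-({[tert-butyl(dimethyl)silyl]oxy}methyl)-3-iodoprop-2-enoate | CC(C)(C)[Si](C)(C)OC/C(C(=O)OCC)=C/I | intermediate
9 | (2Z)-2-({[tert-butyl(dimethyl)silyl]oxy}methyl)-3-iodoprop-2-enoic acid | CC(C)(C)[Si](C)(C)OC/C(C(=O)O)=C/I | intermediate
10 | (2Z)-2-({[tert-butyl(dimethyl)silyl]oxy}methyl)-3-iodoprop-2-enoyl chloride | CC(C)(C)[Si](C)(C)OC/C(C(=O)Cl)=C/I | intermediate (not isolated)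
11 | (1S,2S,4S)-4-bromo-2-(iodomethyl)-1,3,3-trimethylcyclohexyl (2Z)-2-({[tert-butyl(dimethyl)silyl]oxy}methyl)-3-iodoprop-2-enoate | CC1(C)[C@@H](Br)CC[C@](C)(OC(=O)/C(CO[Si](C)(C)C(C)(C)C)=C\I)[C@H]1CI | intermediate
12 | (5aS,7S,9aS)-7-bromo-3-({[tert-butyl(dimethyl)silyl]oxy}methyl)-6,6,9a-trimethyl-5a,6,7,8,9,9a-hexahydro-1-benzoxepin-2(5H)-one | CC1(C)[C@@H](Br)CC[C@]2(C)OC(=O)C(CO[Si](C)(C)C(C)(C)C)=CC[C@@H]12 | intermediate
13 | tert-butyl{[(5aS,7S,9aS)-7-bromo-6,6,9a-trimethyl-2-methylidene-2,5,5a,6,7,8,9,9a-octahydro-1-benzoxepin-3-yl]methoxy}dimethylsilane | CC1(C)[C@@H](Br)CC[C@]2(C)OC(=C)C(CO[Si](C)(C)C(C)(C)C)=CC[C@@H]12 | intermediate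
14 | 9-{[(2S,5aS,7S,9aS)-7-bromo-3-({[tert-butyl(dimethyl)silyl]oxy}methyl)-6,6,9a-trimethyl-2,5,5a,6,7,8,9,9a-octahydro-1-benzoxepin-2-yl]methyl}-9-borabicyclo[3.3.1]nonane | CC1(C)[C@@H](Br)CC[C@]2(C)O[C@@H](CB3C4CCCC3CCC4)C(CO[Si](C)(C)C(C)(C)C)=CC[C@@H]12 | intermediate (not isolated)
15 | [(2R,5aS,7S,9aS)-7-bromo-3-({[tert-butyl(dimethyl)silyl]oxy}methyl)-6,6,9a-trimethyl-2,5,5a,6,7,8,9,9a-octahydro-1-benzoxepin-2-yl]methanol | CC1(C)[C@@H](Br)CC[C@]2(C)O[C@@H](CO)C(CO[Si](C)(C)C(C)(C)C)=CC[C@@H]12 | intermediate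
16 | tert-butyl{[(2R,5aS,7S,9aS)-7-bromo-2-(bromomethyl)-6,6,9a-trimethyl-2,5,5a,6,7,8,9,9a-octahydro-1-benzoxepin-3-yl]methoxy}dimethylsilane | CC1(C)[C@@H](Br)CC[C@]2(C)O[C@@H](CBr)C(CO[Si](C)(C)C(C)(C)C)=CC[C@@H]12 | intermediate
17 | [(2R,5aS,7S,9aS)-7-bromo-2-(bromomethyl)-6,6,9a-trimethyl-2,5,5a,6,7,8,9,9a-octahydro-1-benzoxepin-3-yl]methanol | CC1(C)[C@@H](Br)CC[C@]2(C)O[C@@H](CBr)C(CO)=CC[C@@H]12 | target

**Step count**

Total: 13 steps. Longest linear sequence: 10 steps (steps 1, 2, 3, 4, 8, 9, 10, 11, 12, 13 from geraniol).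

**Steps most likely to fail, with fallbacks**

1. Step 9. The ester must leave its preferred s-trans conformation to close the seven-membered lactone, so intermolecular coupling, hydrodeiodination, loss of the Z geometry at alkenylnickel, or halogen abstraction at the secondary bromide may outrun ring closure. Fallback, setting out from 11 and returning at 13: methylenate the acyclic ester first with Cp2TiMe2 (toluene, 70 °C) to give the 2-alkoxy-1,3-diene tert-butyl{[(2Z)-2-(1-{[(1S,2S,4S)-4-bromo-2-(iodomethyl)-1,3,3-trimethylcyclohexyl]oxy}ethenyl)-3-iodoprop-2-en-1-yl]oxy}dimethylsilane F1. Its enol-ether tether has no conformational penalty, and the same nickel-catalysed reductive alkenyl–alkyl coupling under neutral conditions should then close ring B at C4–C5 to give 13 directly.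

2. Step 2. Enantiofacial control of bromonium formation may be incomplete for a carbonate-terminated substrate, and proton loss from the tertiary cation may compete with carbonate capture. Fallback, setting out from 2 and returning at 4:
   - Cyclise without chiral control using Et2SBr·SbBrCl5 (MeNO2, −25 °C), which should give 3 together with its enantiomer (4aS,6R,8aR)-6-bromo-5,5,8a-trimethylhexahydro-4H-1,3-benzodioxin-2-one F2.
   - Methanolysis (K2CO3, MeOH) then gives 4 and (1R,2S,4R)-4-bromo-2-(hydroxymethyl)-1,3,3-trimethylcyclohexan-1-ol F3.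
   - Acylate the primary hydroxyl with (1S)-camphanic chloride (pyridine, CH2Cl2) to give the diastereomeric esters [(1R,3S,6S)-3-bromo-6-hydroxy-2,2,6-trimethylcyclohexyl]methyl (1S,4R)-camphanate F4 and [(1S,3R,6R)-3-bromo-6-hydroxy-2,2,6-trimethylcyclohexyl]methyl (1S,4R)-camphanate F5.
   - Separate them by chromatography or crystallisation, assign by X-ray, and cleave F4 with K2CO3 in MeOH to return to 4.

3. Step 11. Facial discrimination at C2 may be weak because the borane sits on the exocyclic carbon, away from the axial C9a methyl, and hydroboration of the ring olefin may compete. Fallback, setting out from 13 and returning at 16: treat 13 with N-bromosuccinimide in MeOH–CH2Cl2 over NaHCO3 at −78 °C to give the bromomethyl methyl ketal tert-butyl{[(2R,5aS,7S,9aS)-7-bromo-2-(bromomethyl)-2-methoxy-6,6,9a-trimethyl-2,5,5a,6,7,8,9,9a-octahydro-1-benzoxepin-3-yl]methoxy}dimethylsilane F6 (major epimer drawn; both epimers converge). Reduce it with Et3SiH and BF3·OEt2 (CH2Cl2, −78 °C). Hydride should add to the oxocarbenium carbon itself, as in Ferrier-type allyl oxocarbenium reductions, from the face opposite the C9a methyl, giving 16 directly and bypassing 15.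

**Further compounds**

F1 | step 9 | tert-butyl{[(2Z)-2-(1-{[(1S,2S,4S)-4-bromo-2-(iodomethyl)-1,3,3-trimethylcyclohexyl]oxy}ethenyl)-3-iodoprop-2-en-1-yl]oxy}dimethylsilane | CC1(C)[C@@H](Br)CC[C@](C)(OC(=C)/C(CO[Si](C)(C)C(C)(C)C)=C\I)[C@H]1CI
F2 | step 2 | (4aS,6R,8aR)-6-bromo-5,5,8a-trimethylhexahydro-4H-1,3-benzodioxin-2-one | CC1(C)[C@H](Br)CC[C@@]2(C)OC(=O)OC[C@H]12
F3 | step 2 | (1R,2S,4R)-4-bromo-2-(hydroxymethyl)-1,3,3-trimethylcyclohexan-1-ol | CC1(C)[C@H](Br)CC[C@@](C)(O)[C@@H]1CO
F4 | step 2 | [(1R,3S,6S)-3-bromo-6-hydroxy-2,2,6-trimethylcyclohexyl]methyl (1S,4R)-4,7,7-trimethyl-3-oxo-2-oxabicyclo[2.2.1]heptane-1-carboxylate | CC1(C)[C@@H](Br)CC[C@](C)(O)[C@H]1COC(=O)[C@@]12CC[C@@](C)(C(=O)O1)C2(C)C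
F5 | step 2 | [(1S,3R,6R)-3-bromo-6-hydroxy-2,2,6-trimethylcyclohexyl]methyl (1S,4R)-4,7,7-trimethyl-3-oxo-2-oxabicyclo[2.2.1]heptane-1-carboxylate | CC1(C)[C@H](Br)CC[C@@](C)(O)[C@@H]1COC(=O)[C@@]12CC[C@@](C)(C(=O)O1)C2(C)C
F6 | step 11 | tert-butyl{[(2R,5aS,7S,9aS)-7-bromo-2-(bromomethyl)-2-methoxy-6,6,9a-trimethyl-2,5,5a,6,7,8,9,9a-octahydro-1-benzoxepin-3-yl]methoxy}dimethylsilane | CC1(C)[C@@H](Br)CC[C@]2(C)O[C@@](OC)(CBr)C(CO[Si](C)(C)C(C)(C)C)=CC[C@@H]12
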